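**Retrosynthetic overview**

- Numbering (germacrane): ring A is the ten-membered carbocycle C1–C10; ring B is the γ-lactone C7–C8–O–C12–C11; C13 is the methylene carbon, C14 the methyl on C10, C15 the CH2O carbon on C4.
- The strategy rests on the C6 carbinol next to the trisubstituted C4=C5 alkene of ring A, in which C3 and C6 are cis and C15 sits on C4. This allylic alcohol is what syn addition of an aldehyde carbon (C6) and an alkyl carbon (C3) across the terminal alkyne C5≡C4–C15 delivers.
- Disconnections, backwards: the O15 ester and the C11=C13 methylene (late); C5–C6 and C3–C4 in one nickel-mediated operation that closes ring A; C9–C10 (alkenyl Grignard on a C9 triflate); C7–C8 (succinate syn aldol).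
- Ring order: ring B first (aldol, then lactonization, C7/C8 trans); ring A second, in the key step, which also sets C6.

Key step: step 17

Remark: O15 is carried through the key step as a triethylsilyl ether so that it can later be freed beside a tert-butyldimethylsilyl ether on O6; compounds 2, 5, 14, 25, 35 and 36 are taken as purchasable.

**Route**

Step 1
Reactants: 1 4-tert-butoxy-4-oxobutanoic acid; 2 (4R)-4-benzyl-1,3-oxazolidin-2-one
Product: 4 tert-butyl 4-[(4R)-4-benzyl-2-oxo-1,3-oxazolidin-3-yl]-4-oxobutanoate, via pivalic mixed anhydride 3 (not isolated)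
Conditions: 1, t-BuCOCl, Et3N, THF, −20 °C; then LiCl, 2, −20 °C → rt
Reagents that add atoms: none
Why: N-acylation of the oxazolidinone through the pivalic mixed anhydride with LiCl assistance is the standard entry to succinate imides and leaves the tert-butyl ester untouched.

Step 2
Reactants: 4 succinate imide; 5 2-(benzyloxy)acetaldehyde
Product: 7 tert-butyl (3R,4R)-3-{[(4R)-4-benzyl-2-oxo-1,3-oxazolidin-3-yl]carbonyl}-5-(benzyloxy)-4-hydroxypentanoate, via Z-boron enolate 6 (not isolated)
Conditions: Bu2BOTf, i-Pr2NEt, CH2Cl2, 0 °C; 5, −78 → 0 °C; pH 7 buffer, MeOH, H2O2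
Reagents that add atoms: none
Why: Evans syn aldol; the Z-boron enolate should react through a Zimmerman–Traxler chair on the face away from the benzyl group of the (R)-auxiliary, setting C7 and C8 in the syn relationship that becomes the trans-lactone.

Step 3
Reactants: 7 syn aldol adduct
Product: 8 (4R)-4-benzyl-3-{[(2R,3R)-2-[(benzyloxy)methyl]-5-oxooxolan-3-yl]carbonyl}-1,3-oxazolidin-2-one
Conditions: CF3CO2H, CH2Cl2, 0 °C → rt
Reagents that add atoms: none
Why: Acidolysis of the tert-butyl ester and lactonization of the resulting γ-hydroxy acid should close ring B with the C7 and C8 substituents trans, no stereocentre being touched.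

Step 4
Reactants: 8 lactone imide
Product: 9 (2R,3R)-2-[(benzyloxy)methyl]-5-oxooxolane-3-carboxylic acid
Conditions: LiOH, H2O2, THF/H2O, 0 °C; Na2SO3; HCl to pH 2
Reagents that add atoms: hydrogen peroxide, OO
Why: Hydroperoxide cleaves the exocyclic imide carbonyl selectively (LiOOH hydrolysis of an N-acyloxazolidinone), and any lactone opened by hydroxide should reclose on acidification.

Step 5
Reactants: 9 lactone acid
Product: 10 (4S,5R)-5-[(benzyloxy)methyl]-4-(hydroxymethyl)oxolan-2-one
Conditions: BH3·SMe2, THF, 0 °C → rt; MeOH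
Reagents that add atoms: none
Why: Borane reduces a free carboxylic acid (via the acyloxyborane) much faster than a lactone, so the C6 primary alcohol should form chemoselectively; neutral work-up avoids translactonization.

Step 6
Reactants: 10 hydroxymethyl lactone
Product: 11 (4S,5R)-5-[(benzyloxy)methyl]-4-{[(tert-butyldiphenylsilyl)oxy]methyl}oxolan-2-one
Conditions: t-BuPh2SiCl, imidazole, CH2Cl2, 0 °C → rt
Reagents that add atoms: tert-butyl(chloro)diphenylsilane, CC(C)(C)[Si](Cl)(c1ccccc1)c1ccccc1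
Why: Silylation of the primary alcohol gives an O6 protecting group that should survive hydrogenolysis, triflation, the organocopper step and mild acid.

Step 7
Reactants: 11 benzyl ether
Product: 12 (4S,5R)-4-{[(tert-butyldiphenylsilyl)oxy]methyl}-5-(hydroxymethyl)oxolan-2-one
Conditions: H2 (1 atm), Pd/C, EtOAc, rt
Reagents that add atoms: none
Why: Hydrogenolysis of the benzyl ether frees the C9 hydroxyl without touching the silyl ether or the lactone.

Step 8
Reactants: 12 C9 alcohol
Product: 13 [(2R,3S)-3-{[(tert-butyldiphenylsilyl)oxy]methyl}-5-oxooxolan-2-yl]methyl trifluoromethanesulfonate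
Conditions: (CF3SO2)2O, 2,6-lutidine, CH2Cl2, −78 °C; cold aqueous work-up, used at once
Reagents that add atoms: trifluoromethanesulfonic anhydride, O=S(=O)(OS(=O)(=O)C(F)(F)F)C(F)(F)F
Why: Sulfonylation of the primary alcohol gives a leaving group reactive enough for SN2 at a carbon that is deactivated by the neighbouring C8–O bond.

Step 9
Reactants: 14 pent-3-yn-1-ol
Product: 15 tert-butyl(dimethyl)(pent-3-yn-1-yloxy)silane
Conditions: t-BuMe2SiCl, imidazole, CH2Cl2, rt
Reagents that add atoms: tert-butyl(chloro)dimethylsilane, CC(C)(C)[Si](C)(C)Cl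
Why: Standard silylation protects the future C3 oxygen against the zirconium hydride and the organolithium to come.

Step 10
Reactants: 15 silyl ether of pent-3-yn-1-ol
Product: 17 tert-butyl{[(3E)-4-iodopent-3-en-1-yl]oxy}dimethylsilane, via alkenylzirconocene chloride 16 (not isolated)
Conditions: Cp2Zr(H)Cl (2 equiv), THF, 50 °C; I2, 0 °C
Reagents that add atoms: iodine, II
Why: Hydrozirconation–iodination; syn Zr–H addition under equilibrating conditions should place zirconium on the methyl-bearing alkyne carbon, and iodinolysis with retention gives the E-iodide that maps onto C10(C14)=C1.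

Step 11
Reactants: 13 C9 triflate; 17 E-alkenyl iodide
Product: 20 (4S,5S)-5-[(2E)-5-{[tert-butyl(dimethyl)silyl]oxy}-2-methylpent-2-en-1-yl]-4-{[(tert-butyldiphenylsilyl)oxy]methyl}oxolan-2-one, via alkenyllithium 18 (not isolated), via alkenylmagnesium bromide 19 (not isolated)
Conditions: 17 (1.5 equiv), t-BuLi, Et2O, −78 °C; MgBr2·OEt2, −78 → 0 °C; CuBr·SMe2 (10 mol %), 13, Et2O/THF, −40 → 0 °C
Reagents that add atoms: none
Why: Copper-catalysed cross-coupling of a Grignard reagent with a primary triflate (SN2 at C9); iodine–lithium exchange and the transmetalations proceed with retention, so the E geometry should carry over and C8 is not involved.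

Step 12
Reactants: 20 bis-silyl ether
Product: 21 (4S,5S)-4-{[(tert-butyldiphenylsilyl)oxy]methyl}-5-[(2E)-5-hydroxy-2-methylpent-2-en-1-yl]oxolan-2-one
Conditions: camphorsulfonic acid (10 mol %), MeOH/CH2Cl2, 0 °C
Reagents that add atoms: none
Why: Acid-catalysed methanolysis removes a primary tert-butyldimethylsilyl ether far faster than a tert-butyldiphenylsilyl ether, freeing only O3.

Step 13
Reactants: 21 C3 alcohol
Product: 22 (4S,5S)-4-{[(tert-butyldiphenylsilyl)oxy]methyl}-5-[(2E)-5-iodo-2-methylpent-2-en-1-yl]oxolan-2-one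
Conditions: I2, PPh3, imidazole, CH2Cl2, 0 °C → rt
Reagents that add atoms: iodine, II
Why: Appel-type iodination of the primary alcohol through its alkoxyphosphonium salt should give the C3 iodide cleanly.

Step 14
Reactants: 22 silyl-protected iodide
Product: 23 (4S,5S)-4-(hydroxymethyl)-5-[(2E)-5-iodo-2-methylpent-2-en-1-yl]oxolan-2-one
Conditions: HF·pyridine, pyridine, THF, 0 °C → rt
Reagents that add atoms: none
Why: Buffered fluoride desilylation frees O6 under conditions that spare the primary iodide, the alkene and the lactone.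

Step 15
Reactants: 23 C6 alcohol
Product: 24 (2S,3R)-2-[(2E)-5-iodo-2-methylpent-2-en-1-yl]-5-oxooxolane-3-carbaldehyde
Conditions: Dess–Martin periodinane, pyridine, CH2Cl2, 0 °C → rt; used at once
Reagents that add atoms: none
Why: Dess–Martin oxidation gives the aldehyde under near-neutral conditions; C7 already holds the more stable trans arrangement, so epimerization has no driving force, and the mild medium should avoid β-elimination of the lactone oxygen.

Step 16
Reactants: 25 prop-2-yn-1-ol
Product: 26 triethyl(prop-2-yn-1-yloxy)silane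
Conditions: Et3SiCl, imidazole, CH2Cl2, 0 °C
Reagents that add atoms: chlorotriethylsilane, CC[Si](Cl)(CC)CC
Why: Silylation gives the alkyne component carrying C5, C4 and C15, with an O15 group that can later be removed beside a tert-butyldimethylsilyl ether.

Step 17
Reactants: 24 iodo aldehyde; 26 triethylsilyl propargyl ether
Product: 28 (3aS,4R,5E,9E,11aS)-4-hydroxy-10-methyl-6-{[(triethylsilyl)oxy]methyl}-3a,4,7,8,11,11a-hexahydrocyclodeca[b]furan-2(3H)-one, via alkylzinc iodide 27 (not isolated)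
Conditions: Zn dust (activated with BrCH2CH2Br), LiCl, THF, 25 °C; decanted solution of 27 added over 8 h to Ni(cod)2 (20 mol %) and 26 (3 equiv), THF, 0 °C, final 0.003 M; aq NH4Cl
Reagents that add atoms: none
Why: Proposed new method: zerovalent nickel should bind aldehyde C6 and the terminal alkyne and undergo oxidative cyclization to an oxanickelacyclopentene (C5–C6 bond, nickel on C4) with the tethered zinc acting as Lewis acid on the aldehyde oxygen, after which alkyl transfer from zinc to nickel and C3–C4 reductive elimination return zerovalent nickel. The closest known reaction type is the nickel-catalysed alkylative three-component coupling of an aldehyde, an alkyne and an organozinc, established intermolecularly and for tethered ynals but not with the zinc carried by the aldehyde partner. Ring A is closed by C(sp3)–C(sp2) reductive elimination from an eleven-membered alkyl(alkenyl)nickelacycle, and the syn addition across the alkyne places C3 and C6 cis on C4=C5, the only geometry in which the chain ends can meet. The C6 stereocentre is set in the oxidative cyclization under control of C7: Felkin–Anh approach anti to the C7–C8 bond, with the C11 methylene next to the carbonyl oxygen, leads to the 6R alcohol. Bond formation at the unsubstituted alkyne carbon is secured by the ligand-free, sterically undemanding nickel, alkyl transfer over β-hydride elimination by the phosphine-free medium, and ring closure over oligomerization by slow addition into excess alkyne at high dilution; the LiCl-mediated zinc insertion tolerates the aldehyde because alkylzinc iodides do not add to aldehydes without activation.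

Step 18
Reactants: 28 macrocyclic hydroxy lactone
Product: 29 (3aR,4R,5E,9E,11aS)-4-{[tert-butyl(dimethyl)silyl]oxy}-10-methyl-6-{[(triethylsilyl)oxy]methyl}-3a,4,7,8,11,11a-hexahydrocyclodeca[b]furan-2(3H)-one
Conditions: t-BuMe2SiOSO2CF3, 2,6-lutidine, CH2Cl2, −78 → 0 °C
Reagents that add atoms: tert-butyldimethylsilyl trifluoromethanesulfonate, CC(C)(C)[Si](C)(C)OS(=O)(=O)C(F)(F)F
Why: Silylation of the hindered C6 alcohol blocks the O6 alkoxide, which could otherwise translactonize onto C12 under the basic conditions that follow.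

Step 19
Reactants: 29 protected lactone
Product: 31 C11 (dimethylamino)methyl lactone (C11 epimers), via lithium enolate 30 (not isolated)
Conditions: LiN(i-Pr)2, THF, −78 °C; CH2=NMe2 I, −78 → 0 °C
Reagents that add atoms: dimethyl(methylidene)ammonium iodide, C=[N+](C)C.[I-]
Why: Mannich aminomethylation of the lactone enolate with Eschenmoser's salt adds C13; the new C11 centre is of no consequence because it becomes sp2 in the next step.

Step 20
Reactants: 31 Mannich base
Product: 33 (3aR,4R,5E,9E,11aS)-4-{[tert-butyl(dimethyl)silyl]oxy}-10-methyl-3-methylidene-6-{[(triethylsilyl)oxy]methyl}-3a,4,7,8,11,11a-hexahydrocyclodeca[b]furan-2(3H)-one, via trimethylammonium iodide 32 (not isolated)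
Conditions: MeI, CH2Cl2, rt; sat. aq NaHCO3, rt
Reagents that add atoms: none
Why: N-Methylation followed by base-induced elimination of trimethylamine (E1cB through the acidic C11–H) should give the exocyclic C11=C13 alkene.

Step 21
Reactants: 33 α-methylene lactone
Product: 34 (3aR,4R,5E,9E,11aS)-4-{[tert-butyl(dimethyl)silyl]oxy}-6-(hydroxymethyl)-10-methyl-3-methylidene-3a,4,7,8,11,11a-hexahydrocyclodeca[b]furan-2(3H)-one
Conditions: pyridinium p-toluenesulfonate (10 mol %), MeOH/CH2Cl2, 0 °C
Reagents that add atoms: none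
Why: Mild acid methanolysis removes the primary allylic triethylsilyl ether selectively beside the hindered secondary tert-butyldimethylsilyl ether.

Step 22
Reactants: 35 2-{[tert-butyl(dimethyl)silyl]oxy}acetaldehyde; 36 ethyl 2-(triphenyl-λ5-phosphanylidene)propanoate
Product: 37 ethyl (2E)-4-{[tert-butyl(dimethyl)silyl]oxy}-2-methylbut-2-enoate
Conditions: CH2Cl2, rt
Reagents that add atoms: none
Why: Wittig olefination with a stabilized, α-branched ylide should be E-selective, giving the tiglate-type geometry of the side chain.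

Step 23
Reactants: 37 ethyl ester
Product: 38 (2E)-4-{[tert-butyl(dimethyl)silyl]oxy}-2-methylbut-2-enoic acid
Conditions: LiOH, THF/MeOH/H2O, rt; 1 M HCl to pH 4, 0 °C
Reagents that add atoms: lithium hydroxide, [Li+].[OH-]
Why: Saponification frees the acid; the primary silyl ether tolerates aqueous base and a brief, cold, weakly acidic work-up, and the E isomer is the stable one.

Step 24
Reactants: 34 C15 alcohol; 38 protected hydroxy acid
Product: 39 [(3aR,4R,5E,9E,11aS)-4-{[tert-butyl(dimethyl)silyl]oxy}-10-methyl-3-methylidene-2-oxo-2,3,3a,4,7,8,11,11a-octahydrocyclodeca[b]furan-6-yl]methyl (2E)-4-{[tert-butyl(dimethyl)silyl]oxy}-2-methylbut-2-enoate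
Conditions: dicyclohexylcarbodiimide, 4-(dimethylamino)pyridine (cat.), CH2Cl2, 0 °C → rt
Reagents that add atoms: none
Why: Steglich esterification of the only free hydroxyl, a primary allylic one, needs no site selectivity and runs under conditions the α-methylene lactone tolerates.

Step 25
Reactants: 39 bis-silyl ester
Product: 40 [(3aS,4R,5E,9E,11aS)-4-hydroxy-10-methyl-3-methylidene-2-oxo-2,3,3a,4,7,8,11,11a-octahydrocyclodeca[b]furan-6-yl]methyl (2E)-4-hydroxy-2-methylbut-2-enoate
Conditions: HF·pyridine, pyridine, THF, 0 °C → rt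
Reagents that add atoms: none
Why: Buffered fluoride desilylation removes both tert-butyldimethylsilyl ethers without base, so the ester, the α-methylene lactone and the 8,12-lactone regiochemistry should be preserved.

**Compound list**

1 | 4-tert-butoxy-4-oxobutanoic acid | CC(C)(C)OC(=O)CCC(=O)O | starting material
2 | (4R)-4-benzyl-1,3-oxazolidin-2-one | O=C1N[C@H](Cc2ccccc2)CO1 | starting material
3 | 4-tert-butoxy-4-oxobutanoic pivalic anhydride | CC(C)(C)OC(=O)CCC(=O)OC(=O)C(C)(C)C | intermediate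
4 | tert-butyl 4-[(4R)-4-benzyl-2-oxo-1,3-oxazolidin-3-yl]-4-oxobutanoate | CC(C)(C)OC(=O)CCC(=O)N1[C@H](Cc2ccccc2)COC1=O | intermediate
5 | 2-(benzyloxy)acetaldehyde | O=CCOCc1ccccc1 | starting material
6 | (Z)-dibutylboron enolate of 4 | CCCCB(CCCC)O/C(=C\CC(=O)OC(C)(C)C)N1[C@H](Cc2ccccc2)COC1=O | intermediate
7 | tert-butyl (3R,4R)-3-{[(4R)-4-benzyl-2-oxo-1,3-oxazolidin-3-yl]carbonyl}-5-(benzyloxy)-4-hydroxypentanoate | O=C1OC[C@@H](Cc2ccccc2)N1C(=O)[C@H](CC(=O)OC(C)(C)C)[C@@H](O)COCc1ccccc1 | intermediate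
8 | (4R)-4-benzyl-3-{[(2R,3R)-2-[(benzyloxy)methyl]-5-oxooxolan-3-yl]carbonyl}-1,3-oxazolidin-2-one (trans-lactone) | O=C1OC[C@@H](Cc2ccccc2)N1C(=O)[C@@H]1CC(=O)O[C@H]1COCc1ccccc1 | intermediate
9 | (2R,3R)-2-[(benzyloxy)methyl]-5-oxooxolane-3-carboxylic acid | OC(=O)[C@@H]1CC(=O)O[C@H]1COCc1ccccc1 | intermediate
10 | (4S,5R)-5-[(benzyloxy)methyl]-4-(hydroxymethyl)oxolan-2-one | OC[C@@H]1CC(=O)O[C@H]1COCc1ccccc1 | intermediate
11 | (4S,5R)-5-[(benzyloxy)methyl]-4-{[(tert-butyldiphenylsilyl)oxy]methyl}oxolan-2-one | CC(C)(C)[Si](c1ccccc1)(c1ccccc1)OC[C@@H]1CC(=O)O[C@H]1COCc1ccccc1 | intermediate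
12 | (4S,5R)-4-{[(tert-butyldiphenylsilyl)oxy]methyl}-5-(hydroxymethyl)oxolan-2-one | CC(C)(C)[Si](c1ccccc1)(c1ccccc1)OC[C@@H]1CC(=O)O[C@H]1CO | intermediate
13 | [(2R,3S)-3-{[(tert-butyldiphenylsilyl)oxy]methyl}-5-oxooxolan-2-yl]methyl trifluoromethanesulfonate | CC(C)(C)[Si](c1ccccc1)(c1ccccc1)OC[C@@H]1CC(=O)O[C@H]1COS(=O)(=O)C(F)(F)F | intermediate
14 | pent-3-yn-1-ol | CC#CCCO | starting material
15 | tert-butyl(dimethyl)(pent-3-yn-1-yloxy)silane | CC#CCCO[Si](C)(C)C(C)(C)C | intermediate
16 | chlorobis(cyclopentadienyl)[(2E)-5-{[tert-butyl(dimethyl)silyl]oxy}pent-2-en-2-yl]zirconium (zirconium on the methyl-bearing carbon, cis to the vinylic hydrogen) | C/C(=C\CCO[Si](C)(C)C(C)(C)C)[Zr+2]Cl.c1cc[cH-]c1.c1cc[cH-]c1 | intermediate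
17 | tert-butyl{[(3E)-4-iodopent-3-en-1-yl]oxy}dimethylsilane | C/C(I)=C\CCO[Si](C)(C)C(C)(C)C | intermediate
18 | [(2Z)-5-{[tert-butyl(dimethyl)silyl]oxy}pent-2-en-2-yl]lithium | C/C([Li])=C\CCO[Si](C)(C)C(C)(C)C | intermediate
19 | bromo[(2E)-5-{[tert-butyl(dimethyl)silyl]oxy}pent-2-en-2-yl]magnesium | C/C([Mg]Br)=C\CCO[Si](C)(C)C(C)(C)C | intermediate
20 | (4S,5S)-5-[(2E)-5-{[tert-butyl(dimethyl)silyl]oxy}-2-methylpent-2-en-1-yl]-4-{[(tert-butyldiphenylsilyl)oxy]methyl}oxolan-2-one | CC(C)(C)[Si](c1ccccc1)(c1ccccc1)OC[C@@H]1CC(=O)O[C@H]1C/C(C)=C/CCO[Si](C)(C)C(C)(C)C | intermediate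
21 | (4S,5S)-4-{[(tert-butyldiphenylsilyl)oxy]methyl}-5-[(2E)-5-hydroxy-2-methylpent-2-en-1-yl]oxolan-2-one | CC(C)(C)[Si](c1ccccc1)(c1ccccc1)OC[C@@H]1CC(=O)O[C@H]1C/C(C)=C/CCO | intermediate
22 | (4S,5S)-4-{[(tert-butyldiphenylsilyl)oxy]methyl}-5-[(2E)-5-iodo-2-methylpent-2-en-1-yl]oxolan-2-one | CC(C)(C)[Si](c1ccccc1)(c1ccccc1)OC[C@@H]1CC(=O)O[C@H]1C/C(C)=C/CCI | intermediate
23 | (4S,5S)-4-(hydroxymethyl)-5-[(2E)-5-iodo-2-methylpent-2-en-1-yl]oxolan-2-one | OC[C@@H]1CC(=O)O[C@H]1C/C(C)=C/CCI | intermediate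
24 | (2S,3R)-2-[(2E)-5-iodo-2-methylpent-2-en-1-yl]-5-oxooxolane-3-carbaldehyde | O=C[C@@H]1CC(=O)O[C@H]1C/C(C)=C/CCI | intermediate
25 | prop-2-yn-1-ol | C#CCO | starting material
26 | triethyl(prop-2-yn-1-yloxy)silane | C#CCO[Si](CC)(CC)CC | intermediate
27 | {(3E)-5-[(2S,3R)-3-formyl-5-oxooxolan-2-yl]-4-methylpent-3-en-1-yl}(iodo)zinc | O=C[C@@H]1CC(=O)O[C@H]1C/C(C)=C/CC[Zn]I | intermediate
28 | (3aS,4R,5E,9E,11aS)-4-hydroxy-10-methyl-6-{[(triethylsilyl)oxy]methyl}-3a,4,7,8,11,11a-hexahydrocyclodeca[b]furan-2(3H)-one (trans-fused lactone; C3 and C6 cis on C4=C5) | C1C(=O)O[C@H]2C/C(C)=C/CC/C(CO[Si](CC)(CC)CC)=C\[C@@H](O)[C@H]12 | intermediate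
29 | (3aR,4R,5E,9E,11aS)-4-{[tert-butyl(dimethyl)silyl]oxy}-10-methyl-6-{[(triethylsilyl)oxy]methyl}-3a,4,7,8,11,11a-hexahydrocyclodeca[b]furan-2(3H)-one (same spatial arrangement as 28; the C3a descriptor changes on O-silylation) | C1C(=O)O[C@H]2C/C(C)=C/CC/C(CO[Si](CC)(CC)CC)=C\[C@@H](O[Si](C)(C)C(C)(C)C)[C@H]12 | intermediate
30 | lithium enolate of 29 (C11=C12–OLi) | C1=C(O[Li])O[C@H]2C/C(C)=C/CC/C(CO[Si](CC)(CC)CC)=C\[C@@H](O[Si](C)(C)C(C)(C)C)[C@H]12 | intermediate
31 | 3-[(dimethylamino)methyl] derivative of 29 (C11 epimers, other centres as in 29) | CN(C)CC1C(=O)O[C@H]2C/C(C)=C/CC/C(CO[Si](CC)(CC)CC)=C\[C@@H](O[Si](C)(C)C(C)(C)C)[C@H]12 | intermediate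
32 | N-methyl quaternary ammonium iodide of 31 | C[N+](C)(C)CC1C(=O)O[C@H]2C/C(C)=C/CC/C(CO[Si](CC)(CC)CC)=C\[C@@H](O[Si](C)(C)C(C)(C)C)[C@H]12.[I-] | intermediate
33 | (3aR,4R,5E,9E,11aS)-4-{[tert-butyl(dimethyl)silyl]oxy}-10-methyl-3-methylidene-6-{[(triethylsilyl)oxy]methyl}-3a,4,7,8,11,11a-hexahydrocyclodeca[b]furan-2(3H)-one | C=C1C(=O)O[C@H]2C/C(C)=C/CC/C(CO[Si](CC)(CC)CC)=C\[C@@H](O[Si](C)(C)C(C)(C)C)[C@H]12 | intermediate
34 | (3aR,4R,5E,9E,11aS)-4-{[tert-butyl(dimethyl)silyl]oxy}-6-(hydroxymethyl)-10-methyl-3-methylidene-3a,4,7,8,11,11a-hexahydrocyclodeca[b]furan-2(3H)-one | C=C1C(=O)O[C@H]2C/C(C)=C/CC/C(CO)=C\[C@@H](O[Si](C)(C)C(C)(C)C)[C@H]12 | intermediate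
35 | 2-{[tert-butyl(dimethyl)silyl]oxy}acetaldehyde | O=CCO[Si](C)(C)C(C)(C)C | starting material
36 | ethyl 2-(triphenyl-λ5-phosphanylidene)propanoate | CCOC(=O)C(C)=P(c1ccccc1)(c1ccccc1)c1ccccc1 | starting material
37 | ethyl (2E)-4-{[tert-butyl(dimethyl)silyl]oxy}-2-methylbut-2-enoate | CCOC(=O)/C(C)=C/CO[Si](C)(C)C(C)(C)C | intermediate
38 | (2E)-4-{[tert-butyl(dimethyl)silyl]oxy}-2-methylbut-2-enoic acid | OC(=O)/C(C)=C/CO[Si](C)(C)C(C)(C)C | intermediate
39 | [(3aR,4R,5E,9E,11aS)-4-{[tert-butyl(dimethyl)silyl]oxy}-10-methyl-3-methylidene-2-oxo-2,3,3a,4,7,8,11,11a-octahydrocyclodeca[b]furan-6-yl]methyl (2E)-4-{[tert-butyl(dimethyl)silyl]oxy}-2-methylbut-2-enoate | C=C1C(=O)O[C@H]2C/C(C)=C/CC/C(COC(=O)/C(C)=C/CO[Si](C)(C)C(C)(C)C)=C\[C@@H](O[Si](C)(C)C(C)(C)C)[C@H]12 | intermediate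
40 | [(3aS,4R,5E,9E,11aS)-4-hydroxy-10-methyl-3-methylidene-2-oxo-2,3,3a,4,7,8,11,11a-octahydrocyclodeca[b]furan-6-yl]methyl (2E)-4-hydroxy-2-methylbut-2-enoate | C=C1C(=O)O[C@H]2C/C(C)=C/CC/C(COC(=O)/C(C)=C/CO)=C\[C@@H](O)[C@H]12 | target

**Step count and risks**

Total step count: 25. Longest linear sequence: 20 steps (steps 1–8, 11–15, 17–21, 24 and 25).

Steps most likely to fail:

1. Step 17 (Proposed new method). Intermolecular zinc-to-nickel transfer may outrun ring closure and give oligomers. β-Hydride elimination from the C3 alkylnickel may give the reduced open-chain product. The alkyne may add to the wrong aldehyde face or with the wrong regiochemistry. The aldehyde may also degrade during zinc insertion.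
 Fallback with known chemistry, setting out from 24 and returning at 28. The alkylzinc iodide 27 is formed as in step 17 and joined in a Negishi coupling (Pd(OAc)2, 2-dicyclohexylphosphino-2',6'-dimethoxybiphenyl, THF, rt) with [(2-bromoprop-2-en-1-yl)oxy]triethylsilane F1, itself made from 2-bromoprop-2-en-1-ol with Et3SiCl and imidazole. This gives the aldehyde carrying the C4 1,1-disubstituted alkene, (2S,3R)-2-[(2E)-2-methyl-6-{[(triethylsilyl)oxy]methyl}hepta-2,6-dien-1-yl]-5-oxooxolane-3-carbaldehyde F2. Vinylmagnesium bromide (CH2=CHMgBr, THF, −78 °C) then adds to C6, in the same Felkin–Anh sense, to give the divinyl carbinol (4S,5S)-4-[(1R)-1-hydroxyprop-2-en-1-yl]-5-[(2E)-2-methyl-6-{[(triethylsilyl)oxy]methyl}hepta-2,6-dien-1-yl]oxolan-2-one F3. Ring-closing metathesis (second-generation Grubbs catalyst, toluene, 60 °C, 1 mM) closes ring A at C4=C5, where the ten-membered ring should favour the ring-cis alkene, and arrives at 28.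

2. Step 11. The alkenylmagnesium reagent may attack the lactone carbonyl. Base may eliminate triflate toward the exocyclic enol ether. SN2 of a hindered α-branched alkenyl nucleophile at a carbon next to C8–O may be slow.
 Fallback setting out from 12 and returning at 20. The alcohol is converted (TsCl, pyridine, 0 °C) into the tosylate [(2R,3S)-3-{[(tert-butyldiphenylsilyl)oxy]methyl}-5-oxooxolan-2-yl]methyl 4-methylbenzenesulfonate F4. K2CO3 in MeOH at 0 °C opens the lactone, and the C8 alkoxide closes onto C9 to give the epoxy ester methyl (3S)-4-[(tert-butyldiphenylsilyl)oxy]-3-[(2R)-oxiran-2-yl]butanoate F5. The C8–O bond is never broken, so C8 keeps its configuration. The alkenylmagnesium bromide 19, made as in step 11, with CuI (10 mol %) in THF at −30 °C opens the epoxide at the terminal carbon C9. The C8 alkoxide recloses onto the methyl ester on warming (pyridinium p-toluenesulfonate if needed) and gives 20.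

3. Step 25. Cleavage of the hindered secondary silyl ether at O6 may be slow and force long exposure to HF. During that time proton-induced transannular cyclization of the 1(10),4-diene or allylic ionization at C6 can set in.
 Fallback setting out from 28 and ending at 40, with O6 never protected. Compound 28 is enolized as its alkoxide–enolate dianion (LiN(i-Pr)2, 3 equiv, THF, −78 °C) and treated with dimethyl(methylidene)ammonium iodide to give the hydroxy Mannich base F6. Methylation (MeI) and aq NaHCO3 give the hydroxy α-methylene lactone F7. Pyridinium p-toluenesulfonate in MeOH removes the triethylsilyl group to give the 6,15-diol F8. The primary allylic hydroxyl is acylated selectively with 38 (dicyclohexylcarbodiimide, catalytic 4-(dimethylamino)pyridine, CH2Cl2, −20 °C) to give the mono-ester F9. A short treatment with HF·pyridine/pyridine at 0 °C then has to remove only one primary allylic silyl ether and gives 40.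

Further compounds
F1 | step 17 | [(2-bromoprop-2-en-1-yl)oxy]triethylsilane | C=C(Br)CO[Si](CC)(CC)CC
F2 | step 17 | (2S,3R)-2-[(2E)-2-methyl-6-{[(triethylsilyl)oxy]methyl}hepta-2,6-dien-1-yl]-5-oxooxolane-3-carbaldehyde | O=C[C@@H]1CC(=O)O[C@H]1C/C(C)=C/CCC(=C)CO[Si](CC)(CC)CC
F3 | step 17 | (4S,5S)-4-[(1R)-1-hydroxyprop-2-en-1-yl]-5-[(2E)-2-methyl-6-{[(triethylsilyl)oxy]methyl}hepta-2,6-dien-1-yl]oxolan-2-one | C=C[C@@H](O)[C@@H]1CC(=O)O[C@H]1C/C(C)=C/CCC(=C)CO[Si](CC)(CC)CC
F4 | step 11 | [(2R,3S)-3-{[(tert-butyldiphenylsilyl)oxy]methyl}-5-oxooxolan-2-yl]methyl 4-methylbenzenesulfonate | CC(C)(C)[Si](c1ccccc1)(c1ccccc1)OC[C@@H]1CC(=O)O[C@H]1COS(=O)(=O)c1ccc(C)cc1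
F5 | step 11 | methyl (3S)-4-[(tert-butyldiphenylsilyl)oxy]-3-[(2R)-oxiran-2-yl]butanoate | CC(C)(C)[Si](c1ccccc1)(c1ccccc1)OC[C@H](CC(=O)OC)[C@@H]1CO1
F6 | step 25 | 3-[(dimethylamino)methyl] derivative of 28 (C11 epimers, O6 free) | CN(C)CC1C(=O)O[C@H]2C/C(C)=C/CC/C(CO[Si](CC)(CC)CC)=C\[C@@H](O)[C@H]12
F7 | step 25 | (3aS,4R,5E,9E,11aS)-4-hydroxy-10-methyl-3-methylidene-6-{[(triethylsilyl)oxy]methyl}-3a,4,7,8,11,11a-hexahydrocyclodeca[b]furan-2(3H)-one | C=C1C(=O)O[C@H]2C/C(C)=C/CC/C(CO[Si](CC)(CC)CC)=C\[C@@H](O)[C@H]12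
F8 | step 25 | (3aS,4R,5E,9E,11aS)-4-hydroxy-6-(hydroxymethyl)-10-methyl-3-methylidene-3a,4,7,8,11,11a-hexahydrocyclodeca[b]furan-2(3H)-one | C=C1C(=O)O[C@H]2C/C(C)=C/CC/C(CO)=C\[C@@H](O)[C@H]12
F9 | step 25 | [(3aS,4R,5E,9E,11aS)-4-hydroxy-10-methyl-3-methylidene-2-oxo-2,3,3a,4,7,8,11,11a-octahydrocyclodeca[b]furan-6-yl]methyl (2E)-4-{[tert-butyl(dimethyl)silyl]oxy}-2-methylbut-2-enoate | C=C1C(=O)O[C@H]2C/C(C)=C/CC/C(COC(=O)/C(C)=C/CO[Si](C)(C)C(C)(C)C)=C\[C@@H](O)[C@H]12
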